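**Strategy.** The cyclohexa-1,3-diene ring is cut across both of its double bonds, C1=C2 and C3=C4, so that the hydrogen-only C2–C3 unit becomes acetylene and the remaining four ring carbons an acyclic 1,5-diene. The key step, a tandem cross-enyne/ring-closing metathesis, stitches acetylene between the two olefins of diene 8 and so builds the ring and its conjugated diene in one operation. It exploits the fact that C2 and C3 carry no substituent and that both stereocentres (C5, C6) lie outside the diene. Precursor 8 is a syn-1,2-diol monobenzoate flanked by a vinyl and a 2-(benzoyloxymethyl)vinyl group, made by catalytic asymmetric γ-benzoyloxyallylation of an enal. Ring numbering: C1 bears CH2OBz, C5 OBz, C6 OH.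

Key step: step 5

Assumption: the (S,S)-salen–chromium catalyst of step 4 is taken to deliver the (3R,4R)-syn adduct; should the opposite sense be found, the (R,R)-ligand is used with nothing else changed.

**Step 1**
Reactants: 1 2-methylidenepropane-1,3-diol; 2 benzoyl chloride
Product: 3 2-(hydroxymethyl)prop-2-en-1-yl benzoate
Conditions: 2 (1.0 equiv) added slowly to 1 (3 equiv), Et3N, DMAP (cat.), CH2Cl2, −20 °C to 0 °C
Reagents that add atoms: none
Why: Nucleophilic acyl substitution (O-benzoylation) on a symmetrical diol, where the excess of diol should hold back the dibenzoate; no stereocentre is involved.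

**Step 2**
Reactants: 3 2-(hydroxymethyl)prop-2-en-1-yl benzoate
Product: 4 2-formylprop-2-en-1-yl benzoate
Conditions: Dess–Martin periodinane, CH2Cl2, 0 °C to rt; used without storage
Reagents that add atoms: none
Why: Dess–Martin oxidation should take the primary allylic alcohol to the enal under near-neutral conditions that leave the allylic benzoate and the 1,1-disubstituted olefin untouched.

**Step 3**
Reactants: 5 acrolein; 2 benzoyl chloride
Product: 6 3-chloroprop-1-en-1-yl benzoate (E/Z mixture)
Conditions: ZnCl2 (2 mol%), CH2Cl2, −20 °C to rt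
Reagents that add atoms: none
Why: Lewis-acid-catalysed addition of the acyl chloride to the aldehyde carbonyl followed by allylic 1,3-shift of chloride (net 1,4-addition) should give the γ-acyloxyallyl chloride, both geometrical isomers of which converge in step 4.

**Step 4**
Reactants: 4 2-formylprop-2-en-1-yl benzoate; 6 3-chloroprop-1-en-1-yl benzoate
Product: 8 (3R,4R)-4-(benzoyloxy)-3-hydroxy-2-methylidenehex-5-en-1-yl benzoate, via trimethylsilyl ether 7 (not isolated)
Conditions: CrCl3 (10 mol%), (S,S)-N,N'-bis(3,5-di-tert-butylsalicylidene)-1,2-cyclohexanediamine (10 mol%), Et3N (20 mol%), Mn powder (3 equiv), Me3SiCl (1.5 equiv), MeCN, rt; then 1 M HCl, THF, 0 °C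
Reagents that add atoms: none
Why: Catalytic asymmetric Nozaki–Hiyama–Kishi allylation in which divalent chromium (regenerated by manganese and released from the product by Me3SiCl) turns 6 into a γ-benzoyloxyallyl chromium species that adds through its oxygen-bearing γ-carbon to the aldehyde of 4 only; the salen ligand should control both the aldehyde face and the syn (threo) relation, setting C3 and C4 as (3R,4R), while silylation of the alkoxide as 7 blocks benzoyl migration until the acidic work-up.

**Step 5**
Reactants: 8 (3R,4R)-4-(benzoyloxy)-3-hydroxy-2-methylidenehex-5-en-1-yl benzoate; 9 acetylene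
Product: 11 [(5R,6R)-5-(benzoyloxy)-6-hydroxycyclohexa-1,3-dien-1-yl]methyl benzoate, via ruthenium dienylidene 10 (not isolated)
Conditions: second-generation Grubbs catalyst RuCl2(=CHPh)(PCy3)(H2IMes) (10 mol%), acetylene (2 equiv, fed over 6 h as a dilute CH2Cl2 solution), CH2Cl2 (0.01 M), 40 °C, argon
Reagents that add atoms: none
Why: Proposed new method: the ruthenium alkylidene formed at the monosubstituted C5=C6 vinyl group of 8 should add to acetylene through a ruthenacyclobutene that opens to the conjugated dienylidene 10 (first new C=C), and 10 should then close onto the 2-methylidene group by ring-closing metathesis (second new C=C), the two terminal CH2 groups leaving as ethylene; the closest known reaction type is the tandem cross-enyne/ring-closing metathesis of 1,5-dienes with monosubstituted alkynes to cyclohexa-1,3-dienes, and the new element is parent acetylene as the alkyne. The six-membered ring closes by intramolecular [2+2] cycloaddition/cycloreversion of the dienylidene with the 1,1-disubstituted olefin, so both new double bonds end endocyclic and cis. No stereocentre is formed: the (3R,4R) pair from step 4 lies outside the reacting atoms and is carried through unchanged, which fixes the trans relation of the ring oxygens. The step needs Z geometry at the first new double bond, since only the Z-dienylidene can reach the second olefin; the E isomer should be fed back by secondary metathesis at its internal olefin, while the cyclohexadiene acts as a sink. It also needs one acetylene per diene and not polyene growth, which the slow acetylene feed and the fast six-ring closure are meant to secure; acetylene is the only alkyne that leaves hydrogen on both central diene carbons, so closure onto the 1,1-disubstituted olefin gives a merely trisubstituted double bond. A 1,5-diene cannot undergo ring-closing metathesis by itself, so 8 has no competing cyclisation.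

**Compound list**
1 | 2-methylidenepropane-1,3-diol | C=C(CO)CO | starting material
2 | benzoyl chloride | O=C(Cl)c1ccccc1 | starting material
3 | 2-(hydroxymethyl)prop-2-en-1-yl benzoate | C=C(CO)COC(=O)c1ccccc1 | intermediate
4 | 2-formylprop-2-en-1-yl benzoate | C=C(C=O)COC(=O)c1ccccc1 | intermediate
5 | acrolein (prop-2-enal) | C=CC=O | starting material
6 | 3-chloroprop-1-en-1-yl benzoate (E/Z mixture) | ClCC=COC(=O)c1ccccc1 | intermediate
7 | (3R,4R)-4-(benzoyloxy)-2-methylidene-3-[(trimethylsilyl)oxy]hex-5-en-1-yl benzoate | C=C[C@@H](OC(=O)c1ccccc1)[C@H](O[Si](C)(C)C)C(=C)COC(=O)c1ccccc1 | intermediate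
8 | (3R,4R)-4-(benzoyloxy)-3-hydroxy-2-methylidenehex-5-en-1-yl benzoate | C=C[C@@H](OC(=O)c1ccccc1)[C@H](O)C(=C)COC(=O)c1ccccc1 | intermediate
9 | acetylene | C#C | starting material
10 | ruthenium dienylidene RuCl2(H2IMes)(=CH–CH=CH–R), Z at the new olefin, R = the (1R,2R)-1-(benzoyloxy)-2-hydroxy-3-(benzoyloxymethyl)but-3-enyl chain of 8 | Cl[Ru](Cl)(=C1N(c2c(C)cc(C)cc2C)CCN1c1c(C)cc(C)cc1C)=C/C=C\[C@@H](OC(=O)c1ccccc1)[C@H](O)C(=C)COC(=O)c1ccccc1 | intermediate
11 | [(5R,6R)-5-(benzoyloxy)-6-hydroxycyclohexa-1,3-dien-1-yl]methyl benzoate | O=C(OCC1=CC=C[C@@H](OC(=O)c2ccccc2)[C@@H]1O)c1ccccc1 | target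

**Count.** Total steps: 5. Longest linear sequence: 4 steps (steps 1, 2, 4, 5).

**Steps most likely to fail**

Step 5 (bears the label). The catalyst may be consumed by repeated acetylene insertion (polyene growth) or by vinylidene formation before ring closure, and the E-dienylidene may fail to re-enter the cycle. The fallback uses known chemistry, sets out from 8 and comes back at 11. The free hydroxyl of 8 is silylated with chlorodimethyl(vinyl)silane (Et3N, DMAP, CH2Cl2) to give (3R,4R)-4-(benzoyloxy)-3-{[dimethyl(vinyl)silyl]oxy}-2-methylidenehex-5-en-1-yl benzoate F1. Silicon-tethered ring-closing metathesis between the Si-vinyl and the C5=C6 vinyl groups (Schrock catalyst Mo(=CHCMe2Ph)(=N-2,6-iPr2C6H3)[OCMe(CF3)2]2, benzene, rt) should give the six-membered cyclic alkenylsiloxane 2-[(5R,6R)-5-(benzoyloxy)-2,2-dimethyl-5,6-dihydro-2H-1,2-oxasilin-6-yl]prop-2-en-1-yl benzoate F2, whose ring enforces the Z olefin. Fluoride-promoted Hiyama–Denmark coupling of F2 with vinyl bromide (Pd(dba)2, Bu4NF, THF, rt, quench with AcOH) should replace silicon by vinyl with retention and free the hydroxyl, giving the Z-triene (3R,4R,5Z)-4-(benzoyloxy)-3-hydroxy-2-methylideneocta-5,7-dien-1-yl benzoate F3. Ring-closing metathesis of F3 between the terminal olefin of the diene and the methylidene group (second-generation Grubbs catalyst, CH2Cl2, 40 °C) then gives 11, the two ring double bonds now being made in separate steps.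

Step 4. Facial or syn/anti selectivity may be poor, the enal 4 may undergo chromium-mediated reductive self-coupling, and the benzoyl group may migrate between O3 and O4 on work-up. The fallback sets out from 4 and comes back at 8. Brown γ-alkoxyallylboration of 4 with (Z)-γ-(4-methoxyphenoxy)allyl-diisopinocampheylborane (from allyl 4-methoxyphenyl ether, sBuLi, Ipc2BOMe, BF3·OEt2, −78 °C; pinene enantiomer chosen for the (3R,4R) series; non-basic ethanolamine work-up) should give the syn adduct (3R,4R)-3-hydroxy-4-(4-methoxyphenoxy)-2-methylidenehex-5-en-1-yl benzoate F4. Silylation (tBuMe2SiOTf, 2,6-lutidine) gives (3R,4R)-3-[(tert-butyldimethylsilyl)oxy]-4-(4-methoxyphenoxy)-2-methylidenehex-5-en-1-yl benzoate F5. Oxidative removal of the aryl ether ((NH4)2Ce(NO3)6, MeCN/H2O, 0 °C) gives (3R,4R)-3-[(tert-butyldimethylsilyl)oxy]-4-hydroxy-2-methylidenehex-5-en-1-yl benzoate F6. Benzoylation with 2 (pyridine, DMAP) gives (3R,4R)-4-(benzoyloxy)-3-[(tert-butyldimethylsilyl)oxy]-2-methylidenehex-5-en-1-yl benzoate F7, and acidic desilylation (HF·pyridine, THF) returns 8 without base-induced acyl migration.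

Step 3. Addition of the aroyl chloride may be sluggish and acrolein may polymerise under the Lewis acid. The fallback sets out from 5 and comes back at 6. The more reactive benzoyl bromide is added to 5 (ZnCl2 cat., CH2Cl2, −20 °C) to give 3-bromoprop-1-en-1-yl benzoate (E/Z mixture) F8, and halide exchange by SN2 displacement with LiCl (DMF, rt) converts F8 into 6, the chloride being needed to suppress uncatalysed manganese insertion in step 4.

**Further compounds**
F1 | step 5 | (3R,4R)-4-(benzoyloxy)-3-{[dimethyl(vinyl)silyl]oxy}-2-methylidenehex-5-en-1-yl benzoate | C=C[C@@H](OC(=O)c1ccccc1)[C@H](O[Si](C)(C)C=C)C(=C)COC(=O)c1ccccc1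
F2 | step 5 | 2-[(5R,6R)-5-(benzoyloxy)-2,2-dimethyl-5,6-dihydro-2H-1,2-oxasilin-6-yl]prop-2-en-1-yl benzoate | C[Si]1(C)C=C[C@@H](OC(=O)c2ccccc2)[C@H](O1)C(=C)COC(=O)c1ccccc1
F3 | step 5 | (3R,4R,5Z)-4-(benzoyloxy)-3-hydroxy-2-methylideneocta-5,7-dien-1-yl benzoate | C=C/C=C\[C@@H](OC(=O)c1ccccc1)[C@H](O)C(=C)COC(=O)c1ccccc1
F4 | step 4 | (3R,4R)-3-hydroxy-4-(4-methoxyphenoxy)-2-methylidenehex-5-en-1-yl benzoate | C=C[C@@H](Oc1ccc(OC)cc1)[C@H](O)C(=C)COC(=O)c1ccccc1
F5 | step 4 | (3R,4R)-3-[(tert-butyldimethylsilyl)oxy]-4-(4-methoxyphenoxy)-2-methylidenehex-5-en-1-yl benzoate | C=C[C@@H](Oc1ccc(OC)cc1)[C@H](O[Si](C)(C)C(C)(C)C)C(=C)COC(=O)c1ccccc1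
F6 | step 4 | (3R,4R)-3-[(tert-butyldimethylsilyl)oxy]-4-hydroxy-2-methylidenehex-5-en-1-yl benzoate | C=C[C@@H](O)[C@H](O[Si](C)(C)C(C)(C)C)C(=C)COC(=O)c1ccccc1
F7 | step 4 | (3R,4R)-4-(benzoyloxy)-3-[(tert-butyldimethylsilyl)oxy]-2-methylidenehex-5-en-1-yl benzoate | C=C[C@@H](OC(=O)c1ccccc1)[C@H](O[Si](C)(C)C(C)(C)C)C(=C)COC(=O)c1ccccc1
F8 | step 3 | 3-bromoprop-1-en-1-yl benzoate (E/Z mixture) | BrCC=COC(=O)c1ccccc1
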